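**Retrosynthetic overview**

- Feature: in the oxolane (O1, C2 aryl, C3 CH2OH, C4 aroyl, C5 H2) the chain C5–C4–C3–CH2OH is a masked butenolide. C4 carries an acyl carbon and C3 carries the benzylic C–O carbon C2, which is the pattern of an acyl anion added beta and an aldehyde added alpha.
- Disconnections: O1–C2 (cationic etherification of a triol), then C4–C(acyl) and C3–C2 together in one three-component union of a lithiated aryl dithiane, (5R)-5-(l-menthyloxy)furan-2(5H)-one and 3,4,5-trimethoxybenzaldehyde.
- Ring order: the purchased lactone ring serves only as a stereochemical template and is opened by LiAlH4. The oxolane is the only ring formed (step 4), and the ketone is unmasked last.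
- Stereochemistry: the acetal centre sets C4, C4 sets C3 (lactone 3,4-trans). Switching the ring from the lactone to the oxolane turns this into the 3,4-cis pair, and C2 is set trans to C3 in the cation closure.

Key step: step 2

Remark 1: butenolide 4 is taken as a purchasable single diastereomer (otherwise it is obtained from furfural-derived 5-hydroxyfuran-2(5H)-one and l-menthol by acetalisation and crystallisation).
Remark 2: the aldol carbinol centre of 9 and 10 is expected as an epimer mixture. The (S)-epimer is drawn and named, and both epimers are carried into step 4, where this centre is erased and reset.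

**Route**

Step 1
Reactants: 1 3,4-dimethoxybenzaldehyde; 2 propane-1,3-dithiol
Product: 3 2-(3,4-dimethoxyphenyl)-1,3-dithiane
Conditions: BF3·OEt2 (cat.), CH2Cl2, 0 °C to rt
Reagents that add atoms: none
Why: Lewis acid-catalysed dithioacetalisation of an aromatic aldehyde is a reliable condensation and should give a crystalline dithiane whose C2–H is acidic enough for lithiation; no stereocentre is formed.

Step 2
Reactants: 3 2-(3,4-dimethoxyphenyl)-1,3-dithiane; 4 (5R)-5-(l-menthyloxy)furan-2(5H)-one; 5 3,4,5-trimethoxybenzaldehyde
Product: 9 (3S,4R,5R)-4-[2-(3,4-dimethoxyphenyl)-1,3-dithian-2-yl]-3-[(S)-hydroxy(3,4,5-trimethoxyphenyl)methyl]-5-(l-menthyloxy)dihydrofuran-2(3H)-one, via lithiated dithiane 6 (not isolated), via lithium lactone enolate 7 (not isolated), via lithium aldolate 8 (not isolated)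
Conditions: n-BuLi, THF, −78 to −20 °C; then 4, −78 °C; then 5, −78 °C; sat. aq. NH4Cl at −78 °C
Reagents that add atoms: none
Why: n-BuLi removes the C2–H of 3 to give the sulfur- and aryl-stabilised carbanion 6, which adds in Michael fashion to C4 of butenolide 4 (bond from lactone C4 to the masked acyl carbon) on the face opposite the C5 menthyloxy group, fixing C4 as R; the lithium lactone enolate 7 is then intercepted by aldehyde 5 in an aldol addition (bond from lactone C3 to the carbinol carbon) on the face opposite the new quaternary dithianyl group, fixing C3 as S and the 3,4-trans relation. The closest known reaction type is the tandem conjugate addition and aldol trapping of lithiated 2-aryl-1,3-dithianes on 5-alkoxybutenolides, a Michael-initiated three-component coupling. No ring is closed; the lactone ring of 4 is carried through unchanged. C4 is controlled by the acetal stereocentre of the auxiliary and C3 by C4, while the carbinol centre is governed only by the aldol transition state and need not be controlled. The step needs 1,4- over 1,2-addition, which the soft delocalised aryl dithiane anion in THF at −78 °C should secure, and it needs the aldol to outrun proton transfer and retro-aldol, which a reactive non-enolisable aldehyde added cold and a cold quench should secure.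

Step 3
Reactants: 9 tandem adduct (menthyloxy lactone)
Product: 10 (2R,3R)-2-[2-(3,4-dimethoxyphenyl)-1,3-dithian-2-yl]-3-[(S)-hydroxy(3,4,5-trimethoxyphenyl)methyl]butane-1,4-diol
Conditions: LiAlH4, THF, 0 °C to rt; H2O quench
Reagents that add atoms: none
Why: Hydride reduction of an acyl acetal: the lactone carbonyl is taken to CH2OH and the ring-opened hemiacetal expels l-menthoxide to an aldehyde that is reduced as well, so both lactone termini become primary alcohols while the dithiane, the aryl ethers and the stereocentres (no longer alpha to a carbonyl) are untouched.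

Step 4
Reactants: 10 dithianyl triol
Product: 12 [(2S,3R,4R)-4-[2-(3,4-dimethoxyphenyl)-1,3-dithian-2-yl]-2-(3,4,5-trimethoxyphenyl)oxolan-3-yl]methanol, via benzylic cation 11 (not isolated)
Conditions: camphorsulfonic acid (0.1 equiv), CH2Cl2, 0 °C to rt
Reagents that add atoms: none
Why: Acid-catalysed dehydrative cycloetherification (SN1): the trimethoxybenzylic alcohol ionises from either carbinol epimer to cation 11, the primary hydroxyl on the former acetal carbon captures it in a five-membered closure (the other primary hydroxyl could only give an oxetane), and C2 is set trans to the C3 hydroxymethyl arm because the alternative would place aryl, CH2OH and the bulky dithianyl group all cis, a preference reinforced by the reversibility of benzylic ether formation.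

Step 5
Reactants: 12 dithianyl oxolane
Product: 13 Magnone B, (3,4-dimethoxyphenyl)[(3R,4R,5S)-4-(hydroxymethyl)-5-(3,4,5-trimethoxyphenyl)oxolan-3-yl]methanone
Conditions: MeI (excess), CaCO3, MeCN–H2O (4:1), 40 °C
Reagents that add atoms: water, O
Why: Alkylative dithioacetal hydrolysis: S-methylation makes sulfur a leaving group, the aryl-stabilised thionium ion is captured by water (or transiently by the neighbouring CH2OH), and a second methylation and collapse release the aryl ketone under CaCO3-buffered, near-neutral conditions, so the C4 centre alpha to the new carbonyl and the beta-alkoxy ketone should not see acid or base and the 3,4-cis arrangement should be kept.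

**Compound list**

1 | 3,4-dimethoxybenzaldehyde | COc1ccc(C=O)cc1OC | starting material
2 | propane-1,3-dithiol | SCCCS | starting material
3 | 2-(3,4-dimethoxyphenyl)-1,3-dithiane | COc1ccc(C2SCCCS2)cc1OC | intermediate
4 | (5R)-5-{[(1R,2S,5R)-2-isopropyl-5-methylcyclohexyl]oxy}furan-2(5H)-one | O=C1O[C@@H](O[C@@H]2C[C@H](C)CC[C@H]2C(C)C)C=C1 | starting material
5 | 3,4,5-trimethoxybenzaldehyde | COc1cc(C=O)cc(OC)c1OC | starting material
6 | 2-lithio-2-(3,4-dimethoxyphenyl)-1,3-dithiane | [Li]C1(c2ccc(OC)c(OC)c2)SCCCS1 | intermediate (not isolated)
7 | lithium (4R,5R)-4-[2-(3,4-dimethoxyphenyl)-1,3-dithian-2-yl]-5-(l-menthyloxy)-4,5-dihydrofuran-2-olate | [Li+].[O-]C1=C[C@@H](C2(c3ccc(OC)c(OC)c3)SCCCS2)[C@H](O[C@@H]4C[C@H](C)CC[C@H]4C(C)C)O1 | intermediate (not isolated)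
8 | lithium alkoxide of 9 (aldolate) | O=C1O[C@@H](O[C@@H]2C[C@H](C)CC[C@H]2C(C)C)[C@H](C3(c4ccc(OC)c(OC)c4)SCCCS3)[C@H]1[C@H]([O-])c5cc(OC)c(OC)c(OC)c5.[Li+] | intermediate (not isolated)
9 | (3S,4R,5R)-4-[2-(3,4-dimethoxyphenyl)-1,3-dithian-2-yl]-3-[(S)-hydroxy(3,4,5-trimethoxyphenyl)methyl]-5-(l-menthyloxy)dihydrofuran-2(3H)-one | O=C1O[C@@H](O[C@@H]2C[C@H](C)CC[C@H]2C(C)C)[C@H](C3(c4ccc(OC)c(OC)c4)SCCCS3)[C@H]1[C@H](O)c5cc(OC)c(OC)c(OC)c5 | intermediate
10 | (2R,3R)-2-[2-(3,4-dimethoxyphenyl)-1,3-dithian-2-yl]-3-[(S)-hydroxy(3,4,5-trimethoxyphenyl)methyl]butane-1,4-diol | OC[C@H](C1(c2ccc(OC)c(OC)c2)SCCCS1)[C@H](CO)[C@H](O)c3cc(OC)c(OC)c(OC)c3 | intermediate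
11 | benzylic cation from 10 | OC[C@H](C1(c2ccc(OC)c(OC)c2)SCCCS1)[C@H](CO)[CH+]c3cc(OC)c(OC)c(OC)c3 | intermediate (not isolated)
12 | [(2S,3R,4R)-4-[2-(3,4-dimethoxyphenyl)-1,3-dithian-2-yl]-2-(3,4,5-trimethoxyphenyl)oxolan-3-yl]methanol | COc1ccc(C2(SCCCS2)[C@H]3CO[C@H](c4cc(OC)c(OC)c(OC)c4)[C@H]3CO)cc1OC | intermediate
13 | Magnone B | COc1ccc(C(=O)[C@H]2CO[C@H](c3cc(OC)c(OC)c(OC)c3)[C@H]2CO)cc1OC | target

**Step count**

Total steps: 5. Longest linear sequence: 5 (steps 1 to 5).

**Steps most likely to fail**

1. Step 4. The benzylic cation may be diverted before or after oxygen capture: a dithiane sulfur can attack it (sulfonium formation and ring opening of the thioacetal), the electron-rich dimethoxyphenyl ring can attack it in a Friedel–Crafts closure to an aryltetralin, or the product ether can re-ionise under acid. Fallback: starting from triol 10, the thioacetal would be removed first (MeI, CaCO3, aqueous MeCN, 40 °C) to give the keto triol (2R,3R)-1-(3,4-dimethoxyphenyl)-4-hydroxy-2-(hydroxymethyl)-3-[(S)-hydroxy(3,4,5-trimethoxyphenyl)methyl]butan-1-one F1, probably in equilibrium with a five-membered hemiketal. In F1 there is no sulfur and the aryl ring is deactivated by the carbonyl, so catalytic camphorsulfonic acid in CH2Cl2 at 0 °C should close the oxolane through the same cation. The route is rejoined directly at 13, bypassing 12. The price is that C4 is alpha to a free ketone during the acid step, so the acid must be kept catalytic, cold and brief.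

2. Step 5. Cleavage of the hindered thioacetal may be slow, and on prolonged exposure the C4 centre may be lost by enolisation or by retro-oxa-Michael opening and re-closure, drifting to the more stable 3,4-trans isomer. Fallback: starting from 12, one sulfur would be oxidised (mCPBA, 1 equiv, CH2Cl2, −78 °C) to the monosulfoxide [(2S,3R,4R)-4-[2-(3,4-dimethoxyphenyl)-1-oxido-1,3-dithian-2-yl]-2-(3,4,5-trimethoxyphenyl)oxolan-3-yl]methanol F2 (mixture at sulfur). Dithiane 1-oxides hydrolyse far more readily than dithianes, so dilute aqueous HClO4 in THF at 0 °C should release the ketone within a short time. The route is rejoined at 13.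

3. Step 2. The enolate may be quenched by proton transfer before the aldehyde reacts, the aldolate may revert on warming, or some 1,2-addition may compete, so that the one-flask union stops at the conjugate adduct or gives mixtures. Fallback: starting from 3 and 4, the conjugate addition alone would be run and quenched cold to isolate (4R,5R)-4-[2-(3,4-dimethoxyphenyl)-1,3-dithian-2-yl]-5-(l-menthyloxy)dihydrofuran-2(3H)-one F3. Its enolate would then be regenerated with lithium diisopropylamide, LiN(iPr)2, in THF at −78 °C and treated with aldehyde 5, followed by a cold NH4Cl quench. This separates the two bond formations, so each can be driven to completion. Alkylation anti to the C4 substituent is expected as before, and the route is rejoined at 9.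

**Further compounds**

F1 | step 4 | (2R,3R)-1-(3,4-dimethoxyphenyl)-4-hydroxy-2-(hydroxymethyl)-3-[(S)-hydroxy(3,4,5-trimethoxyphenyl)methyl]butan-1-one | OC[C@H](C(=O)c1ccc(OC)c(OC)c1)[C@H](CO)[C@H](O)c2cc(OC)c(OC)c(OC)c2
F2 | step 5 | [(2S,3R,4R)-4-[2-(3,4-dimethoxyphenyl)-1-oxido-1,3-dithian-2-yl]-2-(3,4,5-trimethoxyphenyl)oxolan-3-yl]methanol | COc1ccc(C2(S(=O)CCCS2)[C@H]3CO[C@H](c4cc(OC)c(OC)c(OC)c4)[C@H]3CO)cc1OC
F3 | step 2 | (4R,5R)-4-[2-(3,4-dimethoxyphenyl)-1,3-dithian-2-yl]-5-(l-menthyloxy)dihydrofuran-2(3H)-one | O=C1C[C@@H](C2(c3ccc(OC)c(OC)c3)SCCCS2)[C@H](O[C@@H]4C[C@H](C)CC[C@H]4C(C)C)O1
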